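**Retrosynthetic overview**

- The target is opened at the aryl O–CH3 bond: the methyl group on the C5 oxygen is installed last, on a catechol-masked pyrogallol, and boron is then removed by diol exchange.
- Feature carrying the strategy: on the benzene ring (numbered from the chain-bearing carbon C1) the oxygens sit on C3, C4 and C5. Without the O-methyl group the arene is a 5-alkylpyrogallol with a mirror plane through C1 and C4. The two hydroxyls that stay free in the target (on C3 and C4) are ortho to each other, so a single boron atom can tie them into a 1,3,2-dioxaborole.
- The symmetric triol ester comes from its tris(benzyl ether) by hydrogenolysis, and that from 3-[3,4,5-tris(benzyloxy)phenyl]propan-1-ol and stearoyl chloride.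
- The alcohol comes from 3,4,5-tris(benzyloxy)benzaldehyde by Horner–Wadsworth–Emmons olefination, conjugate reduction and ester reduction.
- Ring order: the benzene ring is bought. The only ring made is the temporary five-membered dioxaborole (step 6), which is opened again in step 7.

Key step: step 6

Remark on the chemistry: the target has no stereocentre and no stereogenic double bond; the only geometric element in the route, the E alkene of compound 3, is removed in step 2.

**Route**

Step 1
Reactants: 1 3,4,5-tris(benzyloxy)benzaldehyde; 2 triethyl phosphonoacetate
Product: 3 ethyl (E)-3-[3,4,5-tris(benzyloxy)phenyl]prop-2-enoate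
Conditions: NaH, THF, 0 °C to rt
Reagents that add atoms: none
Why: Horner–Wadsworth–Emmons olefination; the stabilised phosphonate anion adds to the aldehyde and the reversible addition funnels through the anti oxaphosphetane, so the E cinnamate should predominate.

Step 2
Reactants: 3 ethyl (E)-3-[3,4,5-tris(benzyloxy)phenyl]prop-2-enoate
Product: 4 ethyl 3-[3,4,5-tris(benzyloxy)phenyl]propanoate
Conditions: NaBH4, NiCl2·6H2O (cat.), EtOH–THF, 0 °C
Reagents that add atoms: none
Why: Nickel boride (Ni2B) conjugate reduction; the boride formed in situ saturates the electron-poor cinnamate C=C while the ester and the aryl benzyl ethers should stay untouched, and ethanol as co-solvent makes any transesterification degenerate.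

Step 3
Reactants: 4 ethyl 3-[3,4,5-tris(benzyloxy)phenyl]propanoate
Product: 5 3-[3,4,5-tris(benzyloxy)phenyl]propan-1-ol
Conditions: LiAlH4, THF, 0 °C; then H2O, aq NaOH
Reagents that add atoms: none
Why: Standard LiAlH4 reduction of an ester to the primary alcohol; benzyl ethers are inert to hydride.

Step 4
Reactants: 5 3-[3,4,5-tris(benzyloxy)phenyl]propan-1-ol; 6 stearoyl chloride
Product: 7 3-[3,4,5-tris(benzyloxy)phenyl]propyl octadecanoate
Conditions: Et3N, DMAP (cat.), CH2Cl2, 0 °C to rt
Reagents that add atoms: none
Why: DMAP-catalysed acylation of the only free hydroxyl by an acid chloride (nucleophilic acyl substitution); all phenols are still masked, so there is no competing O-acylation.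

Step 5
Reactants: 7 3-[3,4,5-tris(benzyloxy)phenyl]propyl octadecanoate
Product: 8 3-(3,4,5-trihydroxyphenyl)propyl octadecanoate
Conditions: H2 (1 atm), 10% Pd/C, THF–EtOH, rt; filtered and concentrated under Ar
Reagents that add atoms: none
Why: Catalytic hydrogenolysis of the three benzylic C–O bonds; the stearate is a non-benzylic alkyl ester and should survive, and handling under argon protects the air-sensitive pyrogallol.

Step 6
Reactants: 8 3-(3,4,5-trihydroxyphenyl)propyl octadecanoate; 9 phenylboronic acid
Product: 11 3-(7-methoxy-2-phenyl-1,3,2-benzodioxaborol-5-yl)propyl octadecanoate, via hydroxy-dioxaborole 10 (not isolated)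
Conditions: PhB(OH)2, toluene, reflux (Dean–Stark), Ar; solvent removed; then K2CO3, MeI, dry DMF, 4 Å MS, rt, Ar; filtered and evaporated under Ar, used crude
Reagents that add atoms: iodomethane (MeI), CI
Why: Phenylboronic acid condenses with the pyrogallol by two successive B–O exchanges, each expelling water that the azeotrope removes; the second is an intramolecular attack of the neighbouring phenol oxygen on trigonal boron (5-exo-trig) that closes the planar 1,3,2-dioxaborole ring. Because a five-membered boronate can only bridge ortho oxygens, boron must take the central C4 oxygen plus one flanking oxygen, and the mirror plane through C1 and C4 of 8 makes the two ways of doing so the same compound 10. K2CO3 then deprotonates the one phenol left, on C5, and its phenoxide displaces iodide from MeI (SN2), forming the O–CH3 bond. The closest known chemistry is the borate- or arylboronate-masked monoalkylation of gallate esters and other catechol-bearing polyphenols. The step needs mono- over polymethylation and flank over centre; both follow from the boronate, which leaves exactly one free hydroxyl, while anhydrous, weakly basic conditions should keep the B–O bonds and the stearate ester intact. No stereocentre is formed.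

Step 7
Reactants: 11 3-(7-methoxy-2-phenyl-1,3,2-benzodioxaborol-5-yl)propyl octadecanoate
Product: 12 3-(3,4-dihydroxy-5-methoxyphenyl)propyl octadecanoate
Conditions: pinacol, THF–H2O, rt, Ar; chromatography on silica
Reagents that add atoms: none
Why: Boronate transesterification (diol exchange); the aliphatic 1,2-diol takes boron from the aryl dioxaborole, as in the standard conversion of catechol boronates into pinacol boronates, and the neutral conditions should leave the ester and the methyl ether alone.

**Compound list**

1 | 3,4,5-tris(benzyloxy)benzaldehyde | O=Cc1cc(OCc2ccccc2)c(OCc2ccccc2)c(OCc2ccccc2)c1 | starting material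
2 | triethyl phosphonoacetate | CCOC(=O)CP(=O)(OCC)OCC | starting material
3 | ethyl (E)-3-[3,4,5-tris(benzyloxy)phenyl]prop-2-enoate | CCOC(=O)/C=C/c1cc(OCc2ccccc2)c(OCc2ccccc2)c(OCc2ccccc2)c1 | intermediate
4 | ethyl 3-[3,4,5-tris(benzyloxy)phenyl]propanoate | CCOC(=O)CCc1cc(OCc2ccccc2)c(OCc2ccccc2)c(OCc2ccccc2)c1 | intermediate
5 | 3-[3,4,5-tris(benzyloxy)phenyl]propan-1-ol | OCCCc1cc(OCc2ccccc2)c(OCc2ccccc2)c(OCc2ccccc2)c1 | intermediate
6 | stearoyl chloride (octadecanoyl chloride) | CCCCCCCCCCCCCCCCCC(=O)Cl | starting material
7 | 3-[3,4,5-tris(benzyloxy)phenyl]propyl octadecanoate | CCCCCCCCCCCCCCCCCC(=O)OCCCc1cc(OCc2ccccc2)c(OCc2ccccc2)c(OCc2ccccc2)c1 | intermediate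
8 | 3-(3,4,5-trihydroxyphenyl)propyl octadecanoate | CCCCCCCCCCCCCCCCCC(=O)OCCCc1cc(O)c(O)c(O)c1 | intermediate
9 | phenylboronic acid | OB(O)c1ccccc1 | starting material
10 | 3-(7-hydroxy-2-phenyl-1,3,2-benzodioxaborol-5-yl)propyl octadecanoate | CCCCCCCCCCCCCCCCCC(=O)OCCCc1cc(O)c2OB(c3ccccc3)Oc2c1 | intermediate
11 | 3-(7-methoxy-2-phenyl-1,3,2-benzodioxaborol-5-yl)propyl octadecanoate | CCCCCCCCCCCCCCCCCC(=O)OCCCc1cc(OC)c2OB(c3ccccc3)Oc2c1 | intermediate
12 | 3-(3,4-dihydroxy-5-methoxyphenyl)propyl octadecanoate | CCCCCCCCCCCCCCCCCC(=O)OCCCc1cc(O)c(O)c(OC)c1 | target

**Step count**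

Total steps: 7. Longest linear sequence: 7 steps (1 to 12).

**Steps most likely to fail**

Step 6. The risk is opening of the B–O bonds during the alkylation, by hydrogencarbonate or traces of water, or boron exchange between molecules. Either would expose the C4 or C3 oxygen to methyl iodide and give over-methylation or methylation at the centre. The fallback replaces the boronate by a base-stable carbon ketal. It sets out from 8, which with dichlorodiphenylmethane and K2CO3 in MeCN at rt under argon should give 3-(7-hydroxy-2,2-diphenyl-1,3-benzodioxol-5-yl)propyl octadecanoate F1; here too symmetry makes the two possible ketals identical. Methylation of the remaining phenol with MeI and K2CO3 in DMF should give 3-(7-methoxy-2,2-diphenyl-1,3-benzodioxol-5-yl)propyl octadecanoate F2. Hydrogenolysis of the diphenylmethylene ketal (H2, 10% Pd/C, THF–MeOH, rt) then returns to the route at 12.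

Step 2. The risk is loss of chemoselectivity on the nickel surface: incomplete saturation of the alkene, partial reduction of the ester, or cleavage of an aryl benzyl ether. The fallback changes the order and type of the reductions. It sets out from 3, which with DIBAL-H in CH2Cl2 at −78 °C should give (E)-3-[3,4,5-tris(benzyloxy)phenyl]prop-2-en-1-ol F3 by 1,2-reduction of the ester. Diimide, generated from 2-nitrobenzenesulfonyl hydrazide and Et3N in CH2Cl2 at rt, then transfers H2 to the C=C in a concerted, metal-free step that cannot touch benzyl ethers. This comes back to the route at 5 and replaces steps 2 and 3.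

Step 5. The risk is stalling of the hydrogenolysis at partly benzylated stages for the waxy, poorly soluble substrate, or oxidative darkening of the triol while the catalyst is filtered off. The fallback is a Lewis-acid debenzylation: it sets out from 7, which with BCl3 and pentamethylbenzene as benzyl-cation scavenger in CH2Cl2 at −78 °C, followed by a methanol quench, should cleave the three aryl benzyl ethers without touching the alkyl ester. It comes back to the route directly at 8, so no compound outside the list arises, F0.

**Further compounds**

F1 | step 6 | 3-(7-hydroxy-2,2-diphenyl-1,3-benzodioxol-5-yl)propyl octadecanoate | CCCCCCCCCCCCCCCCCC(=O)OCCCc1cc(O)c2OC(c3ccccc3)(c3ccccc3)Oc2c1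
F2 | step 6 | 3-(7-methoxy-2,2-diphenyl-1,3-benzodioxol-5-yl)propyl octadecanoate | CCCCCCCCCCCCCCCCCC(=O)OCCCc1cc(OC)c2OC(c3ccccc3)(c3ccccc3)Oc2c1
F3 | step 2 | (E)-3-[3,4,5-tris(benzyloxy)phenyl]prop-2-en-1-ol | OC/C=C/c1cc(OCc2ccccc2)c(OCc2ccccc2)c(OCc2ccccc2)c1
F0 | step 5 | none | none
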